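**Assumption:** the target SMILES has no stereocentre and no stereogenic double bond. The compound is achiral and needs no enantiocontrol. The racemic sp3 centre in 10, 11, 13 and 14 is erased when ring C aromatises.

## Retrosynthetic overview
1. Target ⇒ deacetylation and aromatic Claisen shift (O7 to C8) of a 7-O-prenyl flavonol triacetate ⇒ selective 7-O-prenylation of a flavonol–chromene tetraacetate.
2. Tetraacetate ⇒ one thermal fusion of phloroglucinol (ring A) with an α-acetoxy-β-ketoester that carries an aryl 1,1-dimethylpropargyl ether. Pyran ring D and pyranone ring C close in this one operation.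
3. α-Acetoxy-β-ketoester ⇒ Chan O-to-C acyl shift of an aroyloxyacetate, trapped with Ac2O.
4. Aroyloxyacetate ⇒ 2-bromo-4,5-dimethoxybenzoic acid (ring B) by demethylation, carboxylate alkylation, Stille prenylation and 4-O-propargylation.
5. Ring order: A and B are bought. D closes near 180 °C and C near 240 °C in the same heating programme.

## Route

Step 1
Reactants: 1 2-bromo-4,5-dimethoxybenzoic acid
Product: 2 2-bromo-4,5-dihydroxybenzoic acid
Conditions: BBr3 (3.5 equiv), CH2Cl2, −78 °C to rt; H2O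
Reagents that add atoms: none
Why: BBr3 aryl methyl ether cleavage removes both methyl groups while the aryl bromide and the acid are inert, and it is done first because no acid-sensitive prenyl or chromene unit is present yet.

Step 2
Reactants: 2 2-bromo-4,5-dihydroxybenzoic acid; 3 ethyl bromoacetate
Product: 4 2-ethoxy-2-oxoethyl 2-bromo-4,5-dihydroxybenzoate
Conditions: KHCO3 (1.1 equiv), DMF, rt
Reagents that add atoms: ethyl bromoacetate (3), CCOC(=O)CBr
Why: In this chemoselective carboxylate SN2 alkylation KHCO3 ionises only the carboxylic acid and not the phenols, so the carboxylate alone displaces bromide and installs the acyloxyacetate needed in step 5.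

Step 3
Reactants: 4 2-ethoxy-2-oxoethyl 2-bromo-4,5-dihydroxybenzoate; 5 tributyl(3-methylbut-2-en-1-yl)stannane
Product: 6 2-ethoxy-2-oxoethyl 4,5-dihydroxy-2-(3-methylbut-2-en-1-yl)benzoate
Conditions: Pd(PPh3)4 (5 mol %), 5 (1.5 equiv), DMF, 95 °C, Ar
Reagents that add atoms: tributyl(3-methylbut-2-en-1-yl)stannane (5), CCCC[Sn](CCCC)(CCCC)CC=C(C)C
Why: In this Stille coupling zerovalent palladium inserts into the C–Br bond activated by the ortho ester and the stannane transfers its alpha carbon, giving the linear prenyl arene under neutral conditions that spare the catechol and both esters.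

Step 4
Reactants: 6 2-ethoxy-2-oxoethyl 4,5-dihydroxy-2-(3-methylbut-2-en-1-yl)benzoate; 7 3-chloro-3-methylbut-1-yne
Product: 8 2-ethoxy-2-oxoethyl 5-hydroxy-4-[(2-methylbut-3-yn-2-yl)oxy]-2-(3-methylbut-2-en-1-yl)benzoate
Conditions: K2CO3 (1.1 equiv), KI (0.2 equiv), CuI (5 mol %), DMF, 55 °C, Ar
Reagents that add atoms: 3-chloro-3-methylbut-1-yne (7), C#CC(C)(C)Cl
Why: In this regioselective copper-assisted Williamson-type propargylation the 4-OH para to the ester carbonyl is clearly the more acidic phenol, so one equivalent of carbonate forms only that phenoxide, which captures the copper-stabilised 1,1-dimethylpropargyl electrophile.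

Step 5
Reactants: 8 2-ethoxy-2-oxoethyl 5-hydroxy-4-[(2-methylbut-3-yn-2-yl)oxy]-2-(3-methylbut-2-en-1-yl)benzoate; 9 acetic anhydride
Product: 11 ethyl 2-acetoxy-3-{5-acetoxy-4-[(2-methylbut-3-yn-2-yl)oxy]-2-(3-methylbut-2-en-1-yl)phenyl}-3-oxopropanoate (racemic), via dilithium salt of hydroxy ketoester 10 (not isolated)
Conditions: LiN(iPr)2 (2.2 equiv), THF, −78 to −20 °C; then Ac2O (2.5 equiv), −78 °C to rt
Reagents that add atoms: acetic anhydride (9), CC(=O)OC(C)=O
Why: In this Chan rearrangement the ester enolate attacks its own aroyl carbonyl (oxirane alkoxide, then C–O cleavage) and moves the aroyl group from O to C, after which Ac2O caps the alkoxide and the phenoxide, the alkyne C–H being the least acidic site and staying protonated at this base loading, and the new stereocentre is racemic and is erased in step 6.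

Step 6
Reactants: 11 ethyl 2-acetoxy-3-{5-acetoxy-4-[(2-methylbut-3-yn-2-yl)oxy]-2-(3-methylbut-2-en-1-yl)phenyl}-3-oxopropanoate; 12 phloroglucinol; 9 acetic anhydride
Product: 16 2-[8-acetoxy-2,2-dimethyl-5-(3-methylbut-2-en-1-yl)-2H-chromen-6-yl]-4-oxo-4H-chromene-3,5,7-triyl triacetate, via chromene ketoester 13 (not isolated), via open diketone 14 (not isolated), via flavonol diacetate 15 (not isolated)
Conditions: 12 (2 equiv), Ph2O, Ar stream, 180 °C (30 min) then 240 °C (45 min); cool to 60 °C; Ac2O, pyridine, DMAP (cat.)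
Reagents that add atoms: phloroglucinol (12), Oc1cc(O)cc(O)c1; acetic anhydride (9), CC(=O)OC(C)=O
Why: Proposed new method: two known uncatalysed thermal processes are run on one substrate in one heating programme, namely (a) the aryl 1,1-dimethylpropargyl ether rearrangement ([3,3] shift to C3, the only free ortho carbon, then enolisation, [1,5]-H shift and oxa-6π electrocyclisation), which closes ring D to 13 near 180 °C, and (b) the Mentzer thermal chromone synthesis, in which the β-ketoester loses ethanol to an acylketene that acylates phloroglucinol (O-acylation, thermal Fries shift) to diketone 14, whose ortho OH adds to the aroyl carbonyl and loses water to close ring C, 14 being the same 2-acyloxy-1,3-diketone type that closes to a 3-acyloxyflavone in the Allan–Robinson flavonol synthesis; both processes are neutral, symmetric phloroglucinol allows only one regioisomer, and the closing peracetylation merges any acetyl-scrambled material into the single tetraacetate 16.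

Step 7
Reactants: 16 2-[8-acetoxy-2,2-dimethyl-5-(3-methylbut-2-en-1-yl)-2H-chromen-6-yl]-4-oxo-4H-chromene-3,5,7-triyl triacetate; 17 1-bromo-3-methylbut-2-ene
Product: 19 2-[8-acetoxy-2,2-dimethyl-5-(3-methylbut-2-en-1-yl)-2H-chromen-6-yl]-7-[(3-methylbut-2-en-1-yl)oxy]-4-oxo-4H-chromene-3,5-diyl diacetate, via potassium salt of 7-phenol 18 (not isolated)
Conditions: 17 (1.3 equiv), K2CO3 (1.5 equiv), KI (cat.), dry acetone, reflux
Reagents that add atoms: 1-bromo-3-methylbut-2-ene (17), CC(C)=CCBr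
Why: In this Jurd-type selective alkylation of a flavonoid peracetate the 7-acetate is conjugated with the C4 carbonyl, is the most electrophilic ester and releases the best phenoxide, so carbonate cleaves it alone and the phenoxide is prenylated in situ (Williamson ether synthesis).

Step 8
Reactants: 19 2-[8-acetoxy-2,2-dimethyl-5-(3-methylbut-2-en-1-yl)-2H-chromen-6-yl]-7-[(3-methylbut-2-en-1-yl)oxy]-4-oxo-4H-chromene-3,5-diyl diacetate
Product: 21 broussoflavonol D, via rearranged triacetate 20 (not isolated)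
Conditions: PhNEt2, 200 °C, 1 h, Ar; cool; K2CO3 (4 equiv), MeOH–THF, 0 °C to rt, Ar; cold 1 M HCl to pH 4
Reagents that add atoms: none
Why: The aromatic Claisen [3,3] shift inverts the O-prenyl unit into the 1,1-dimethylallyl group and is expected to favour C8, because with the 5-OH acetylated (no chelate) the C7–C8 bond of the benzopyranone has the higher double-bond character and C6 is crowded by the 5-acetate, and the following carbonate-mediated methanolysis removes the three acetates without touching any alkene, no stereocentre being formed.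

## Compound list
1 | 2-bromo-4,5-dimethoxybenzoic acid | COc1cc(Br)c(C(=O)O)cc1OC | starting material
2 | 2-bromo-4,5-dihydroxybenzoic acid | O=C(O)c1cc(O)c(O)cc1Br | intermediate
3 | ethyl bromoacetate | CCOC(=O)CBr | starting material
4 | 2-ethoxy-2-oxoethyl 2-bromo-4,5-dihydroxybenzoate | CCOC(=O)COC(=O)c1cc(O)c(O)cc1Br | intermediate
5 | tributyl(3-methylbut-2-en-1-yl)stannane | CCCC[Sn](CCCC)(CCCC)CC=C(C)C | starting material
6 | 2-ethoxy-2-oxoethyl 4,5-dihydroxy-2-(3-methylbut-2-en-1-yl)benzoate | CCOC(=O)COC(=O)c1cc(O)c(O)cc1CC=C(C)C | intermediate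
7 | 3-chloro-3-methylbut-1-yne | C#CC(C)(C)Cl | starting material
8 | 2-ethoxy-2-oxoethyl 5-hydroxy-4-[(2-methylbut-3-yn-2-yl)oxy]-2-(3-methylbut-2-en-1-yl)benzoate | CCOC(=O)COC(=O)c1cc(O)c(OC(C)(C)C#C)cc1CC=C(C)C | intermediate
9 | acetic anhydride | CC(=O)OC(C)=O | starting material
10 | ethyl 2-hydroxy-3-{5-hydroxy-4-[(2-methylbut-3-yn-2-yl)oxy]-2-(3-methylbut-2-en-1-yl)phenyl}-3-oxopropanoate (racemic; present as dilithium salt, not isolated) | CCOC(=O)C(O)C(=O)c1cc(O)c(OC(C)(C)C#C)cc1CC=C(C)C | intermediate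
11 | ethyl 2-acetoxy-3-{5-acetoxy-4-[(2-methylbut-3-yn-2-yl)oxy]-2-(3-methylbut-2-en-1-yl)phenyl}-3-oxopropanoate (racemic) | CCOC(=O)C(OC(C)=O)C(=O)c1cc(OC(C)=O)c(OC(C)(C)C#C)cc1CC=C(C)C | intermediate
12 | phloroglucinol (benzene-1,3,5-triol) | Oc1cc(O)cc(O)c1 | starting material
13 | ethyl 2-acetoxy-3-[8-acetoxy-2,2-dimethyl-5-(3-methylbut-2-en-1-yl)-2H-chromen-6-yl]-3-oxopropanoate (racemic, not isolated) | CCOC(=O)C(OC(C)=O)C(=O)c1cc(OC(C)=O)c2OC(C)(C)C=Cc2c1CC=C(C)C | intermediate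
14 | 2-acetoxy-1-[8-acetoxy-2,2-dimethyl-5-(3-methylbut-2-en-1-yl)-2H-chromen-6-yl]-3-(2,4,6-trihydroxyphenyl)propane-1,3-dione (racemic, not isolated) | CC(=O)OC(C(=O)c1c(O)cc(O)cc1O)C(=O)c1cc(OC(C)=O)c2OC(C)(C)C=Cc2c1CC=C(C)C | intermediate
15 | 3-acetoxy-2-[8-acetoxy-2,2-dimethyl-5-(3-methylbut-2-en-1-yl)-2H-chromen-6-yl]-5,7-dihydroxy-4H-chromen-4-one (not isolated) | CC(=O)Oc1c(-c2cc(OC(C)=O)c3OC(C)(C)C=Cc3c2CC=C(C)C)oc2cc(O)cc(O)c2c1=O | intermediate
16 | 2-[8-acetoxy-2,2-dimethyl-5-(3-methylbut-2-en-1-yl)-2H-chromen-6-yl]-4-oxo-4H-chromene-3,5,7-triyl triacetate | CC(=O)Oc1c(-c2cc(OC(C)=O)c3OC(C)(C)C=Cc3c2CC=C(C)C)oc2cc(OC(C)=O)cc(OC(C)=O)c2c1=O | intermediate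
17 | 1-bromo-3-methylbut-2-ene (prenyl bromide) | CC(C)=CCBr | starting material
18 | 2-[8-acetoxy-2,2-dimethyl-5-(3-methylbut-2-en-1-yl)-2H-chromen-6-yl]-7-hydroxy-4-oxo-4H-chromene-3,5-diyl diacetate (present as potassium phenoxide, not isolated) | CC(=O)Oc1c(-c2cc(OC(C)=O)c3OC(C)(C)C=Cc3c2CC=C(C)C)oc2cc(O)cc(OC(C)=O)c2c1=O | intermediate
19 | 2-[8-acetoxy-2,2-dimethyl-5-(3-methylbut-2-en-1-yl)-2H-chromen-6-yl]-7-[(3-methylbut-2-en-1-yl)oxy]-4-oxo-4H-chromene-3,5-diyl diacetate | CC(=O)Oc1c(-c2cc(OC(C)=O)c3OC(C)(C)C=Cc3c2CC=C(C)C)oc2cc(OCC=C(C)C)cc(OC(C)=O)c2c1=O | intermediate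
20 | 2-[8-acetoxy-2,2-dimethyl-5-(3-methylbut-2-en-1-yl)-2H-chromen-6-yl]-7-hydroxy-8-(2-methylbut-3-en-2-yl)-4-oxo-4H-chromene-3,5-diyl diacetate (not isolated) | CC(=O)Oc1c(-c2cc(OC(C)=O)c3OC(C)(C)C=Cc3c2CC=C(C)C)oc2c(C(C)(C)C=C)c(O)cc(OC(C)=O)c2c1=O | intermediate
21 | broussoflavonol D (achiral) | C=CC(C)(C)c1c(O)cc(O)c2c(=O)c(O)c(-c3cc(O)c4c(c3CC=C(C)C)C=CC(C)(C)O4)oc12 | target

## Step count and risks
Total step count: 8. Longest linear sequence: 8 (from 1). All other inputs (3, 5, 7, 9, 12, 17) are bought.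

**Step 5.** The aroyl group is hindered by the ortho prenyl group and is electron-rich. It also sits beside a phenoxide and a terminal alkyne. Enolate self-condensation or over-acetylation could therefore outrun the acyl shift.

The fallback replaces the intramolecular O-to-C shift with an intermolecular decarboxylative Claisen condensation followed by oxidative acetoxylation. It sets out from 8 and comes back at 11. LiOH in aqueous THF at 50 °C cleaves both esters of 8 to 5-hydroxy-4-[(2-methylbut-3-yn-2-yl)oxy]-2-(3-methylbut-2-en-1-yl)benzoic acid F1. Ac2O and pyridine, with an aqueous work-up, give 5-acetoxy-4-[(2-methylbut-3-yn-2-yl)oxy]-2-(3-methylbut-2-en-1-yl)benzoic acid F2. Carbonyldiimidazole, then KO2CCH2CO2Et, MgCl2 and Et3N (Masamune–Brooks homologation), give ethyl 3-{5-acetoxy-4-[(2-methylbut-3-yn-2-yl)oxy]-2-(3-methylbut-2-en-1-yl)phenyl}-3-oxopropanoate F3. Pb(OAc)4 in benzene at rt acetoxylates the enol carbon faster than it attacks the trisubstituted alkene, giving 11.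

**Step 6.** Several things can go wrong. The α-acetoxy acylketene may decompose, the ketoester may be hydrolysed and decarboxylated by the water formed, or phloroglucinol may add to the chromene or prenyl alkenes at 240 °C.

The fallback closes the rings one at a time and builds ring C from a chalcone. It sets out from 8 and comes back at 19.
- Heating 8 alone in PhNEt2 at 190 °C closes ring D to 2-ethoxy-2-oxoethyl 8-hydroxy-2,2-dimethyl-5-(3-methylbut-2-en-1-yl)-2H-chromene-6-carboxylate F4.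
- LiAlH4 in THF gives 6-(hydroxymethyl)-2,2-dimethyl-5-(3-methylbut-2-en-1-yl)-2H-chromen-8-ol F5.
- MnO2 in CH2Cl2 gives 8-hydroxy-2,2-dimethyl-5-(3-methylbut-2-en-1-yl)-2H-chromene-6-carbaldehyde F6.
- Separately, bought 2,4,6-trihydroxyacetophenone is alkylated at its only unchelated OH with 17 (K2CO3, acetone) to 1-{2,6-dihydroxy-4-[(3-methylbut-2-en-1-yl)oxy]phenyl}ethanone F7.
- Claisen–Schmidt condensation of F6 and F7 (KOH, EtOH) gives (E)-1-{2,6-dihydroxy-4-[(3-methylbut-2-en-1-yl)oxy]phenyl}-3-[8-hydroxy-2,2-dimethyl-5-(3-methylbut-2-en-1-yl)-2H-chromen-6-yl]prop-2-en-1-one F8.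
- Algar–Flynn–Oyamada oxidation (H2O2, NaOH, MeOH) closes ring C. The two ortho OH groups are equivalent, so only one product can form, 3,5-dihydroxy-2-[8-hydroxy-2,2-dimethyl-5-(3-methylbut-2-en-1-yl)-2H-chromen-6-yl]-7-[(3-methylbut-2-en-1-yl)oxy]-4H-chromen-4-one F9.
- Ac2O, pyridine and DMAP give 19.

**Step 8.** Some C6 isomer may form. The o-(1,1-dimethylallyl)phenol may also drift into abnormal Claisen or dihydrofuran products on prolonged heating.

The fallback moves the sigmatropic step to a symmetric ring A block before ring C exists, and fixes the regiochemistry through the ring closure. It sets out from 8 and 17, by way of aldehyde F6 and ketone F7 of the previous paragraph, and comes back at 21.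
- The two ortho carbons of F7 are equivalent, so heating (PhNEt2, 170 °C) gives only 1-[2,4,6-trihydroxy-3-(2-methylbut-3-en-2-yl)phenyl]ethanone F10.
- MOMCl (2.2 equiv) and iPr2NEt cap the 4-OH and the unhindered 6-OH. The chelated, hindered 2-OH stays free in 1-[2-hydroxy-4,6-bis(methoxymethoxy)-3-(2-methylbut-3-en-2-yl)phenyl]ethanone F11.
- KOH in EtOH with F6 gives (E)-1-[2-hydroxy-4,6-bis(methoxymethoxy)-3-(2-methylbut-3-en-2-yl)phenyl]-3-[8-hydroxy-2,2-dimethyl-5-(3-methylbut-2-en-1-yl)-2H-chromen-6-yl]prop-2-en-1-one F12.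
- Algar–Flynn–Oyamada closure can use only the OH next to the tert-alkyl group. This places that group at C8 in 3-hydroxy-2-[8-hydroxy-2,2-dimethyl-5-(3-methylbut-2-en-1-yl)-2H-chromen-6-yl]-5,7-bis(methoxymethoxy)-8-(2-methylbut-3-en-2-yl)-4H-chromen-4-one F13.
- Brief 2 M HCl in MeOH at 50 °C gives 21.

## Further compounds
F1 | step 5 | 5-hydroxy-4-[(2-methylbut-3-yn-2-yl)oxy]-2-(3-methylbut-2-en-1-yl)benzoic acid | OC(=O)c1cc(O)c(OC(C)(C)C#C)cc1CC=C(C)C
F2 | step 5 | 5-acetoxy-4-[(2-methylbut-3-yn-2-yl)oxy]-2-(3-methylbut-2-en-1-yl)benzoic acid | CC(=O)Oc1cc(C(=O)O)c(CC=C(C)C)cc1OC(C)(C)C#C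
F3 | step 5 | ethyl 3-{5-acetoxy-4-[(2-methylbut-3-yn-2-yl)oxy]-2-(3-methylbut-2-en-1-yl)phenyl}-3-oxopropanoate | CCOC(=O)CC(=O)c1cc(OC(C)=O)c(OC(C)(C)C#C)cc1CC=C(C)C
F4 | step 6 | 2-ethoxy-2-oxoethyl 8-hydroxy-2,2-dimethyl-5-(3-methylbut-2-en-1-yl)-2H-chromene-6-carboxylate | CCOC(=O)COC(=O)c1cc(O)c2OC(C)(C)C=Cc2c1CC=C(C)C
F5 | step 6 | 6-(hydroxymethyl)-2,2-dimethyl-5-(3-methylbut-2-en-1-yl)-2H-chromen-8-ol | OCc1cc(O)c2OC(C)(C)C=Cc2c1CC=C(C)C
F6 | step 6 | 8-hydroxy-2,2-dimethyl-5-(3-methylbut-2-en-1-yl)-2H-chromene-6-carbaldehyde | O=Cc1cc(O)c2OC(C)(C)C=Cc2c1CC=C(C)C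
F7 | step 6 | 1-{2,6-dihydroxy-4-[(3-methylbut-2-en-1-yl)oxy]phenyl}ethanone | CC(=O)c1c(O)cc(OCC=C(C)C)cc1O
F8 | step 6 | (E)-1-{2,6-dihydroxy-4-[(3-methylbut-2-en-1-yl)oxy]phenyl}-3-[8-hydroxy-2,2-dimethyl-5-(3-methylbut-2-en-1-yl)-2H-chromen-6-yl]prop-2-en-1-one | O=C(/C=C/c1cc(O)c2OC(C)(C)C=Cc2c1CC=C(C)C)c1c(O)cc(OCC=C(C)C)cc1O
F9 | step 6 | 3,5-dihydroxy-2-[8-hydroxy-2,2-dimethyl-5-(3-methylbut-2-en-1-yl)-2H-chromen-6-yl]-7-[(3-methylbut-2-en-1-yl)oxy]-4H-chromen-4-one | O=c1c(O)c(-c2cc(O)c3OC(C)(C)C=Cc3c2CC=C(C)C)oc2cc(OCC=C(C)C)cc(O)c12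
F10 | step 8 | 1-[2,4,6-trihydroxy-3-(2-methylbut-3-en-2-yl)phenyl]ethanone | CC(=O)c1c(O)cc(O)c(C(C)(C)C=C)c1O
F11 | step 8 | 1-[2-hydroxy-4,6-bis(methoxymethoxy)-3-(2-methylbut-3-en-2-yl)phenyl]ethanone | CC(=O)c1c(OCOC)cc(OCOC)c(C(C)(C)C=C)c1O
F12 | step 8 | (E)-1-[2-hydroxy-4,6-bis(methoxymethoxy)-3-(2-methylbut-3-en-2-yl)phenyl]-3-[8-hydroxy-2,2-dimethyl-5-(3-methylbut-2-en-1-yl)-2H-chromen-6-yl]prop-2-en-1-one | O=C(/C=C/c1cc(O)c2OC(C)(C)C=Cc2c1CC=C(C)C)c1c(OCOC)cc(OCOC)c(C(C)(C)C=C)c1O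
F13 | step 8 | 3-hydroxy-2-[8-hydroxy-2,2-dimethyl-5-(3-methylbut-2-en-1-yl)-2H-chromen-6-yl]-5,7-bis(methoxymethoxy)-8-(2-methylbut-3-en-2-yl)-4H-chromen-4-one | C=CC(C)(C)c1c(OCOC)cc(OCOC)c2c(=O)c(O)c(-c3cc(O)c4c(c3CC=C(C)C)C=CC(C)(C)O4)oc12
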